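**Plan**

- Ring A is numbered C1 (prenyl), C2, C3, C4 (OH), C5 (CHO), C6 (aroyl); ring B is the benzodioxane. The retrosynthesis first returns the C5 aldehyde to a diethyl acetal, then cuts C1–C6 and C4–C5 of ring A after re-forming an oxygen bridge from the C4 oxygen to C1.
- What allows this cut: prenyl-bearing C1 and hydroxyl-bearing C4 are para, and the two carbonyl-bearing carbons C5 and C6 lie side by side between them. C1–C2–C3–C4 with the phenol oxygen is therefore a 2-prenylfuran, and C5–C6 is a disubstituted alkyne, an aryl ynone with the acetal on its far carbon.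
- The ynone is cut between alkyne and carbonyl carbon into a ring B aldehyde and lithiated 3,3-diethoxypropyne. The dioxane is cut at both alkyl C–O bonds into 2,3-dihydroxy-5-methylbenzaldehyde and an epoxy sulfonate made from prenol.
- Forward order: the ring B dioxane first (catechol dianion alkylation, then epoxide opening), then the ynone chain, then ring A by furan cycloaddition and bridge opening, and last the acetal hydrolysis.
- The single stereocentre comes from a Sharpless asymmetric epoxidation of prenol with L-(+)-tartrate. The (S)-epoxide carbon is inverted to the (R) dioxane carbon when a phenoxide opens it, and no later step touches it.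

Key step: step 7

Remark on the chemistry: the dioxane stereocentre of the target is read as (R). Acetal 18, a salicylaldehyde-type acetal, is assumed to survive a base-quenched, non-acidic work-up; any material that has already lost the acetal is 19 and is carried through step 8.

**Route**

Step 1
Reactants: 1 prenol (3-methylbut-2-en-1-ol)
Product: 3 [(2S)-3,3-dimethyloxiran-2-yl]methyl 4-methylbenzenesulfonate, via (S)-epoxy alcohol 2 (not isolated)
Conditions: Ti(OiPr)4 (5 mol %), L-(+)-diisopropyl tartrate (6 mol %), t-BuOOH (2 equiv), 4 Å MS, CH2Cl2, −20 °C; P(OMe)3, −20 °C; then TsCl, Et3N, DMAP (cat.), −10 °C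
Reagents that add atoms: tert-butyl hydroperoxide, CC(C)(C)OO; 4-methylbenzenesulfonyl chloride, Cc1ccc(cc1)S(=O)(=O)Cl
Why: Sharpless asymmetric epoxidation of a primary allylic alcohol: with the L-(+)-tartrate ligand the titanium–tartrate–hydroperoxide complex delivers oxygen to the alkene face that gives the (S)-epoxide, which sets the only stereocentre of the route, and sulfonylation in the same flask (after reduction of surplus hydroperoxide) avoids isolating the small, water-soluble epoxy alcohol and gives a sulfonate that can be purified and, if crystalline, enriched by recrystallisation.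

Step 2
Reactants: 4 2-hydroxy-3-methoxy-5-methylbenzaldehyde
Product: 5 2,3-dihydroxy-5-methylbenzaldehyde
Conditions: BBr3 (2.5 equiv), CH2Cl2, −78 °C → rt; H2O
Reagents that add atoms: none
Why: Lewis-acid cleavage of an aryl methyl ether with BBr3, routine for ortho-vanillin-type aldehydes, should free the second phenol without harming the formyl or the ring methyl group.

Step 3
Reactants: 5 2,3-dihydroxy-5-methylbenzaldehyde; 3 [(2S)-3,3-dimethyloxiran-2-yl]methyl 4-methylbenzenesulfonate
Product: 8 (3R)-3-(2-hydroxypropan-2-yl)-7-methyl-2,3-dihydro-1,4-benzodioxine-5-carbaldehyde, via disodium catecholate 6 (not isolated), via epoxy ether phenoxide 7 (not isolated)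
Conditions: NaH (2.05 equiv), DMSO, rt; 3 (1.0 equiv), rt, then 60 °C; 1 M HCl to pH 6
Reagents that add atoms: none
Why: Williamson etherification of a catechol dianion followed by 6-exo-tet epoxide opening: the phenoxide meta to the formyl group is not conjugated to it and is the more nucleophilic, so it should displace the primary tosylate, and the remaining ortho-formyl phenoxide then attacks the less substituted epoxide carbon with SN2 inversion, which turns the (S)-epoxide carbon into the (R)-configured dioxane carbon and releases the tertiary alcohol.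

Step 4
Reactants: 8 (3R)-3-(2-hydroxypropan-2-yl)-7-methyl-2,3-dihydro-1,4-benzodioxine-5-carbaldehyde; 9 3,3-diethoxyprop-1-yne
Product: 11 4,4-diethoxy-1-[(3R)-3-(2-hydroxypropan-2-yl)-7-methyl-2,3-dihydro-1,4-benzodioxin-5-yl]but-2-yn-1-ol (both carbinol epimers), via lithium acetylide 10 (not isolated)
Conditions: 9 (2.6 equiv), n-BuLi (2.5 equiv), THF, −78 °C; 8, −78 → 0 °C; H2O
Reagents that add atoms: none
Why: 1,2-addition of a lithium acetylide to an aryl aldehyde, with the first equivalent consumed by the tertiary hydroxyl, whose lithium alkoxide is inert; the new carbinol centre forms without control, which does not matter because it is oxidised in step 5.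

Step 5
Reactants: 11 4,4-diethoxy-1-[(3R)-3-(2-hydroxypropan-2-yl)-7-methyl-2,3-dihydro-1,4-benzodioxin-5-yl]but-2-yn-1-ol
Product: 12 4,4-diethoxy-1-[(3R)-3-(2-hydroxypropan-2-yl)-7-methyl-2,3-dihydro-1,4-benzodioxin-5-yl]but-2-yn-1-one
Conditions: MnO2 (activated, 20 equiv), CH2Cl2, rt
Reagents that add atoms: none
Why: MnO2 oxidation is selective for the benzylic and propargylic secondary alcohol and should leave the tertiary alcohol, the acetal and the dioxane stereocentre untouched.

Step 6
Reactants: 13 furan; 14 prenyl bromide (1-bromo-3-methylbut-2-ene)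
Product: 16 2-(3-methylbut-2-en-1-yl)furan (2-prenylfuran), via 2-lithiofuran 15 (not isolated)
Conditions: 13 (1.5 equiv), n-BuLi (1.0 equiv), THF, 0 °C → rt; 14, −78 °C → rt
Reagents that add atoms: none
Why: α-Lithiation of furan and SN2 alkylation of 2-lithiofuran with a primary allylic bromide is the standard entry to 2-alkylfurans, and the excess of furan makes dialkylation unlikely.

Step 7
Reactants: 12 4,4-diethoxy-1-[(3R)-3-(2-hydroxypropan-2-yl)-7-methyl-2,3-dihydro-1,4-benzodioxin-5-yl]but-2-yn-1-one; 16 2-prenylfuran
Product: 18 [2-(diethoxymethyl)-3-hydroxy-6-(3-methylbut-2-en-1-yl)phenyl][(3R)-3-(2-hydroxypropan-2-yl)-7-methyl-2,3-dihydro-1,4-benzodioxin-5-yl]methanone, via 7-oxanorbornadiene 17 (not isolated)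
Conditions: 16 (5 equiv), toluene, 80 °C, sealed tube; excess 16 removed in vacuo; ZnI2 (0.5 equiv), CH2Cl2, −20 → 0 °C; Et3N, then NaHCO3 (aq)
Reagents that add atoms: none
Why: The electron-rich 2-alkylfuran 16 adds as the diene to the electron-poor alkyne of ynone 12 in a thermal, normal-electron-demand intermolecular [4+2] cycloaddition (Diels–Alder reaction of a furan with an acetylenic ketone), which closes the six-membered carbocycle of ring A by forming C1–C6 and C4–C5 in one asynchronous event and gives 7-oxanorbornadiene 17. ZnI2 then binds the bridging oxygen and ionises the C1–O bond, and loss of the C4 proton from the cyclohexadienyl cation aromatises the ring to the C4 phenol, the known Lewis-acid isomerisation of 7-oxanorbornadienes to phenols. The cycloaddition must join the unsubstituted furan α-carbon (future C4), its most nucleophilic terminus, to the acetal-bearing alkyne carbon β to the ketone (future C5), its most electrophilic carbon; this is the same "ortho" orientation that 2-alkylfurans show with propiolates, and it also pairs the less hindered furan terminus with the more hindered alkyne carbon. The bridge must open at C1, which is secured because that cleavage gives a tertiary cation with charge on C1, C3 and C5, away from the acyl-bearing C6, whereas cleavage at C4 would put charge on C6 and leave no proton to lose at C1. No lasting stereocentre is made: the two bridgehead centres of 17 form as a mixture of diastereomers relative to the dioxane centre and both vanish on aromatisation, while the remote (R) centre is not involved. The acetal, the prenyl alkene and the tertiary alcohol have to survive, which is why the cycloaddition is run without acid, the surplus furan is removed before the Lewis acid is added, and a mild zinc halide is used in substoichiometric amount at low temperature.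

Step 8
Reactants: 18 [2-(diethoxymethyl)-3-hydroxy-6-(3-methylbut-2-en-1-yl)phenyl][(3R)-3-(2-hydroxypropan-2-yl)-7-methyl-2,3-dihydro-1,4-benzodioxin-5-yl]methanone
Product: 19 6-hydroxy-2-{[(3R)-3-(2-hydroxypropan-2-yl)-7-methyl-2,3-dihydro-1,4-benzodioxin-5-yl]carbonyl}-3-(3-methylbut-2-en-1-yl)benzaldehyde (CNP0373866.1)
Conditions: PPTS (0.2 equiv), acetone/H2O (10:1), rt
Reagents that add atoms: water, O
Why: Acid-catalysed acetal hydrolysis, unusually easy here because the ortho-hydroxyl stabilises the intermediate oxocarbenium ion, so a weak pyridinium acid in wet acetone should suffice and leave the prenyl alkene and the tertiary alcohol alone.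

**Compound list**

1 | prenol (3-methylbut-2-en-1-ol) | CC(C)=CCO | starting material
2 | [(2S)-3,3-dimethyloxiran-2-yl]methanol | OC[C@@H]1OC1(C)C | intermediate
3 | [(2S)-3,3-dimethyloxiran-2-yl]methyl 4-methylbenzenesulfonate | Cc1ccc(cc1)S(=O)(=O)OC[C@@H]1OC1(C)C | intermediate
4 | 2-hydroxy-3-methoxy-5-methylbenzaldehyde | COc1cc(C)cc(C=O)c1O | starting material
5 | 2,3-dihydroxy-5-methylbenzaldehyde | Cc1cc(O)c(O)c(C=O)c1 | intermediate
6 | disodium 3-formyl-5-methylbenzene-1,2-diolate | Cc1cc([O-])c([O-])c(C=O)c1.[Na+].[Na+] | intermediate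
7 | sodium 2-{[(2S)-3,3-dimethyloxiran-2-yl]methoxy}-6-formyl-4-methylphenolate | Cc1cc(OC[C@@H]2OC2(C)C)c([O-])c(C=O)c1.[Na+] | intermediate
8 | (3R)-3-(2-hydroxypropan-2-yl)-7-methyl-2,3-dihydro-1,4-benzodioxine-5-carbaldehyde | Cc1cc(C=O)c2O[C@@H](C(C)(C)O)COc2c1 | intermediate
9 | 3,3-diethoxyprop-1-yne | C#CC(OCC)OCC | starting material
10 | lithium 3,3-diethoxyprop-1-yn-1-ide | [Li+].[C-]#CC(OCC)OCC | intermediate
11 | 4,4-diethoxy-1-[(3R)-3-(2-hydroxypropan-2-yl)-7-methyl-2,3-dihydro-1,4-benzodioxin-5-yl]but-2-yn-1-ol (both carbinol epimers) | CCOC(OCC)C#CC(O)c1cc(C)cc2c1O[C@@H](C(C)(C)O)CO2 | intermediate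
12 | 4,4-diethoxy-1-[(3R)-3-(2-hydroxypropan-2-yl)-7-methyl-2,3-dihydro-1,4-benzodioxin-5-yl]but-2-yn-1-one | CCOC(OCC)C#CC(=O)c1cc(C)cc2c1O[C@@H](C(C)(C)O)CO2 | intermediate
13 | furan | c1ccoc1 | starting material
14 | prenyl bromide (1-bromo-3-methylbut-2-ene) | CC(C)=CCBr | starting material
15 | 2-lithiofuran (furan-2-yllithium) | [Li]c1ccco1 | intermediate
16 | 2-(3-methylbut-2-en-1-yl)furan (2-prenylfuran) | CC(C)=CCc1ccco1 | intermediate
17 | [3-(diethoxymethyl)-1-(3-methylbut-2-en-1-yl)-7-oxabicyclo[2.2.1]hepta-2,5-dien-2-yl][(3R)-3-(2-hydroxypropan-2-yl)-7-methyl-2,3-dihydro-1,4-benzodioxin-5-yl]methanone (both bridgehead diastereomers) | CC(C)=CCC12C=CC(O1)C(C(OCC)OCC)=C2C(=O)c1cc(C)cc2c1O[C@@H](C(C)(C)O)CO2 | intermediate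
18 | [2-(diethoxymethyl)-3-hydroxy-6-(3-methylbut-2-en-1-yl)phenyl][(3R)-3-(2-hydroxypropan-2-yl)-7-methyl-2,3-dihydro-1,4-benzodioxin-5-yl]methanone | CC(C)=CCc1ccc(O)c(C(OCC)OCC)c1C(=O)c1cc(C)cc2c1O[C@@H](C(C)(C)O)CO2 | intermediate
19 | 6-hydroxy-2-{[(3R)-3-(2-hydroxypropan-2-yl)-7-methyl-2,3-dihydro-1,4-benzodioxin-5-yl]carbonyl}-3-(3-methylbut-2-en-1-yl)benzaldehyde | CC(C)=CCc1ccc(O)c(C=O)c1C(=O)c1cc(C)cc2c1O[C@@H](C(C)(C)O)CO2 | target

**Step count**

Total: 8 steps. Longest linear sequence: 6 steps (steps 2, 3, 4, 5, 7, 8 from 4; equally steps 1, 3, 4, 5, 7, 8 from 1).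

**Steps most likely to fail**

1. Step 7. The cycloaddition may be slow or revert, because the alkyne of 12 is internal and activated by one carbonyl only. Once ZnI2 is present, the acetal may ionise and be captured by furan or by the new phenol instead of the bridge opening cleanly. Fallback, from 8 back to 19: the acetal is replaced by a second acceptor. Lithiated methyl propiolate (LiN(iPr)2, THF, −78 °C, 2.5 equiv) should add to 8 to give the hydroxy ynoate F1, and MnO2 should oxidise it to the keto ynoate F2. The alkyne of this aroylpropiolate carries two acceptors and should add 16 near room temperature without acid to give the oxanorbornadiene ester F3; the ketone, the stronger acceptor, still directs the unsubstituted furan α-carbon to the ester-bearing alkyne carbon. With no acetal present, the bridge can be opened with BF3·OEt2 at low temperature to give the salicylate ester F4. LiAlH4 then reduces ester and ketone to the benzylic diol F5, and Dess–Martin periodinane (excess, NaHCO3, CH2Cl2) oxidises both carbinols to give 19.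

2. Step 3. Alkylation may occur at the wrong phenol oxygen, which after ring closure would give the regioisomeric dioxane, or the opening of the hindered epoxide may be sluggish or take the 7-endo course. Fallback, from 4 back to 8: the two oxygens are kept apart by protection instead of by nucleophilicity. The free hydroxyl of 4, the one that must end on the stereogenic carbon, is masked as the aryl tosylate F6 (TsCl, Et3N, CH2Cl2). BBr3 then frees only the other oxygen to give the hydroxy tosylate F7, and alkylation with 3 (K2CO3, DMF, 50 °C) can occur only there, giving the epoxy ether tosylate F8. KOH in aqueous methanol at 50 °C cleaves the aryl sulfonate, and the phenoxide released closes the dioxane as in step 3 to give 8.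

3. Step 6. 2-Lithiofuran may attack the tertiary terminus of the allylic bromide (SN2′) and give the reverse-prenyl isomer, and the volatile product may be lost on isolation. Fallback, from 13 back to 16: 2-lithiofuran 15 is alkylated with allyl bromide, for which both modes of attack give the same product, 2-allylfuran F9. Olefin cross-metathesis with 2-methylbut-2-ene (second-generation Grubbs catalyst, neat alkene, 40 °C) then converts the allyl into the prenyl group to give 16.

**Further compounds**

F1 | step 7 | methyl 4-hydroxy-4-[(3R)-3-(2-hydroxypropan-2-yl)-7-methyl-2,3-dihydro-1,4-benzodioxin-5-yl]but-2-ynoate (both carbinol epimers) | COC(=O)C#CC(O)c1cc(C)cc2c1O[C@@H](C(C)(C)O)CO2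
F2 | step 7 | methyl 4-[(3R)-3-(2-hydroxypropan-2-yl)-7-methyl-2,3-dihydro-1,4-benzodioxin-5-yl]-4-oxobut-2-ynoate | COC(=O)C#CC(=O)c1cc(C)cc2c1O[C@@H](C(C)(C)O)CO2
F3 | step 7 | methyl 3-{[(3R)-3-(2-hydroxypropan-2-yl)-7-methyl-2,3-dihydro-1,4-benzodioxin-5-yl]carbonyl}-4-(3-methylbut-2-en-1-yl)-7-oxabicyclo[2.2.1]hepta-2,5-diene-2-carboxylate (both bridgehead diastereomers) | CC(C)=CCC12C=CC(O1)C(C(=O)OC)=C2C(=O)c1cc(C)cc2c1O[C@@H](C(C)(C)O)CO2
F4 | step 7 | methyl 6-hydroxy-2-{[(3R)-3-(2-hydroxypropan-2-yl)-7-methyl-2,3-dihydro-1,4-benzodioxin-5-yl]carbonyl}-3-(3-methylbut-2-en-1-yl)benzoate | CC(C)=CCc1ccc(O)c(C(=O)OC)c1C(=O)c1cc(C)cc2c1O[C@@H](C(C)(C)O)CO2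
F5 | step 7 | 3-{hydroxy[(3R)-3-(2-hydroxypropan-2-yl)-7-methyl-2,3-dihydro-1,4-benzodioxin-5-yl]methyl}-2-(hydroxymethyl)-4-(3-methylbut-2-en-1-yl)phenol (both carbinol epimers) | CC(C)=CCc1ccc(O)c(CO)c1C(O)c1cc(C)cc2c1O[C@@H](C(C)(C)O)CO2
F6 | step 3 | 2-formyl-6-methoxy-4-methylphenyl 4-methylbenzenesulfonate | COc1cc(C)cc(C=O)c1OS(=O)(=O)c1ccc(C)cc1
F7 | step 3 | 2-formyl-6-hydroxy-4-methylphenyl 4-methylbenzenesulfonate | Cc1cc(O)c(OS(=O)(=O)c2ccc(C)cc2)c(C=O)c1
F8 | step 3 | 2-{[(2S)-3,3-dimethyloxiran-2-yl]methoxy}-6-formyl-4-methylphenyl 4-methylbenzenesulfonate | Cc1cc(OC[C@@H]2OC2(C)C)c(OS(=O)(=O)c2ccc(C)cc2)c(C=O)c1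
F9 | step 6 | 2-(prop-2-en-1-yl)furan (2-allylfuran) | C=CCc1ccco1
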